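The readings were generated by integration for an exercise, and the scatter is random.

Per hour, the ratio [target]/[substrate] climbed faster in larch, at 0.936 h⁻¹ up to 15.0 h, than in elm, at 0.0662 h⁻¹ up to 96.0 h.

| flask | substrate | free enzyme | temperature | remark | time |
|---|---|---|---|---|---|
| elm | 0.18 M | 9 µM | 0 °C | run made earlier |  |
| larch | 0.18 M | 36 µM | 20 °C | run made earlier |  |
| delta | 0.18 M | 18 µM | 35 °C |  | 15 h |
| alpha | 0.18 M | 18 µM | 5 °C |  | 15 h |
| gamma | 0.18 M | 18 µM | 20 °C |  | 15 h |

| run | time / h | target / % | substrate / % |
|---|---|---|---|
| elm | 8.00 | 29.9 | 70.6 |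
| elm | 25.0 | 60.3 | 40.3 |
| elm | 50.0 | 76.0 | 24.4 |
| elm | 60.0 | 78.7 | 21.1 |
| elm | 96.0 | 86.4 | 13.6 |
| larch | 3.00 | 72.4 | 27.4 |
| larch | 5.00 | 82.4 | 17.3 |
| larch | 8.00 | 87.8 | 12.1 |
| larch | 15.0 | 94.1 | 6.7 |
| larch | 30.0 | 96.0 | 3.9 |

(standard deviation of a reading: 0.5 percentage points)

- the best flask by amount of target, in percent of the substrate charged; "all alike" if 1.5 percentage points covers them all (delta / alpha / gamma / all alike)
- amount of target at the end, in percent of the substrate charged, delta
- amount of target at the end, in percent of the substrate charged, alpha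
- amount of target at the end, in percent of the substrate charged, gamma



Two chemists read these runs. The first holds that heat just speeds the enzyme. Taking the climb as proportional to free enzyme, larch beats elm per µM by a factor 3.54. Carrying that factor on from 20 °C to 35 °C gives my own figure for the climb rate, the rise per hour of [target]/[substrate] in delta while its free enzyme works: 1.21 h⁻¹. Kept up for 15 h, that climb gives 94.8% target.

The forecast takes this side with its own reckoning. It names delta as best, with 93.5% for delta (range 84% to 96.5%), 72% for alpha and 87% for gamma, shading delta down because “The larch tail slackens slightly”.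

The second chemist holds that free enzyme dies (thermal inactivation), so the climb lasts as long as the enzyme does. The forecast's delta needs 11.9 h of working time at this climb. Larch slowed to 0.705 h⁻¹ over its later readings, and read as enzyme death, with much scatter, that is a lifetime near 52.8 h at 20 °C, longer than delta needs. She gives no figure for delta but a test: for the forecast's number, its enzyme must last about 11.9 h at 35 °C.

The flasks give 22.3% for delta, 72.7% for alpha and 87.2% for gamma, so gamma is best.

    free enzyme → unfolded enzyme (k = 3.00 × 10⁻⁶ s⁻¹, Ea = 283 kJ mol⁻¹)
    substrate + free enzyme → target + free enzyme, rate k2*[substrate]^2*[free enzyme]/(1 + ([substrate]/Kh2)^2) (0.250 M, k = 45.0 L² mol⁻² s⁻¹, Ea = 43.0 kJ mol⁻¹)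
    (constants at 20 °C)

Delta holds 0% free enzyme at 7.50 h, and its target stands at 22.3% after 150 h. At the climb rate 1.21 h⁻¹, its ratio of target to the 78% substrate left is worth 0.238 h of work, far below 11.9 h. The first view keeps the colder flasks, where free enzyme stands at >99.9% in alpha and 85.0% in gamma at 15.0 h. For a neighbour of delta charged with 7.2 × 10⁻⁵ M of free enzyme, I scale the climb rate in proportion to that charge, so the same working time gives 1.15 for the ratio, or 53.5% target. That flask gives 56.8%, with 0% free enzyme at 15.0 h.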